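**Plan**

- Retrosynthesis: the C3 centre is taken back to the racemic isoflavanone, with the C4 carbinol as a temporary oxidation level. Ring C is then cut at O1–C2 and C4–C4a in one stroke, giving the mono-ester of resorcinol with a 2-arylacrylic acid. That ester is cut at its acyl–O bond to a 1-arylvinyl triflate, CO and resorcinol, and the prenyl group is cut from C5' of ring B.
- Forward: ring B is dressed first (silyl ether, Stille prenylation, enol triflate). A carbonylative esterification joins it to ring A through the ester oxygen. Light then moves the acyl group from oxygen to carbon, and the freed phenol closes ring C (photo-Fries rearrangement/oxa-Michael cascade).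
- Enabling feature: ring A is a resorcinol, with O1 and the C7 oxygen meta to each other, so the ring carbons ortho and para to the ester oxygen both become C4a once the acyl group has arrived. C2 is an unsubstituted CH2 β to the C4 carbonyl, so the phenol ortho to the new ketone closes ring C 6-endo.
- Stereochemistry: C3 is the only stereocentre and is enolizable. It is left racemic through the key step, then fixed as S by asymmetric transfer hydrogenation with dynamic kinetic resolution (cis-(3S,4S) alcohol). It is kept through a non-enolizing reoxidation of C4 and a buffered desilylation.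
- TIPS = tri(propan-2-yl)silyl throughout.

Key step: step 5

Assumption: the (S,S) ruthenium catalyst of step 7 is taken to attack the chromanone carbonyl with the facial sense it shows with 1-tetralone and chroman-4-one, which corresponds to the (4S) carbinol and hence to the (3S) series.

**Route**

Step 1
Reactants: 1 1-(5-bromo-2-hydroxy-4-methoxyphenyl)ethanone
Product: 2 1-[5-bromo-4-methoxy-2-(TIPS-oxy)phenyl]ethanone
Conditions: TIPSOTf, 2,6-lutidine, CH2Cl2, 0 °C
Reagents that add atoms: tri(propan-2-yl)silyl trifluoromethanesulfonate, CC(C)[Si](OS(=O)(=O)C(F)(F)F)(C(C)C)C(C)C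
Why: Silylation of the hydrogen-bonded phenol with the reactive silyl triflate and a hindered pyridine base (silyl ether formation) masks the only acidic OH before the enolate chemistry of step 3 with a group that is inert to light and comes off with fluoride at the end.

Step 2
Reactants: 2 1-[5-bromo-4-methoxy-2-(TIPS-oxy)phenyl]ethanone; 3 tributyl(3-methylbut-2-en-1-yl)stannane
Product: 4 1-[4-methoxy-5-(3-methylbut-2-en-1-yl)-2-(TIPS-oxy)phenyl]ethanone
Conditions: Pd(PPh3)4 (5 mol %), DMF, 100 °C
Reagents that add atoms: none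
Why: Stille coupling of the aryl bromide with the prenylstannane under zerovalent palladium catalysis should place the prenyl group at C5' with bond formation at the unhindered CH2 terminus of the allyl unit, the ketone and the silyl ether being inert under these neutral conditions.

Step 3
Reactants: 4 1-[4-methoxy-5-(3-methylbut-2-en-1-yl)-2-(TIPS-oxy)phenyl]ethanone
Product: 5 1-[4-methoxy-5-(3-methylbut-2-en-1-yl)-2-(TIPS-oxy)phenyl]ethenyl trifluoromethanesulfonate
Conditions: KN(SiMe3)2, THF, −78 °C; then PhNTf2, −78 → 0 °C; chromatography on Et3N-deactivated silica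
Reagents that add atoms: N-phenylbis(trifluoromethanesulfonimide), O=S(=O)(N(c1ccccc1)S(=O)(=O)C(F)(F)F)C(F)(F)F
Why: Kinetic deprotonation of the methyl ketone and O-sulfonylation of the potassium enolate (enol triflate formation) should give the 1-arylvinyl triflate, the bulk of the TIPS group holding back silyl transfer from the ortho oxygen to the enolate oxygen at −78 °C.

Step 4
Reactants: 5 1-[4-methoxy-5-(3-methylbut-2-en-1-yl)-2-(TIPS-oxy)phenyl]ethenyl trifluoromethanesulfonate; 6 resorcinol (benzene-1,3-diol)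
Product: 7 3-hydroxyphenyl 2-[4-methoxy-5-(3-methylbut-2-en-1-yl)-2-(TIPS-oxy)phenyl]prop-2-enoate
Conditions: Pd(OAc)2 (5 mol %), Xantphos (6 mol %), CO (1 atm), Et3N, 6 (5 equiv), MeCN, 45 °C
Reagents that add atoms: carbon monoxide, [C-]#[O+]
Why: Oxidative addition of the vinyl triflate to zerovalent palladium, CO insertion and phenolysis of the acylpalladium by resorcinol (palladium-catalysed aryloxycarbonylation) should give the aryl 2-arylacrylate, and the fivefold excess of the symmetrical diol should hold the reaction at the mono-ester.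

Step 5
Reactants: 7 3-hydroxyphenyl 2-[4-methoxy-5-(3-methylbut-2-en-1-yl)-2-(TIPS-oxy)phenyl]prop-2-enoate
Product: 9 racemic 7-hydroxy-3-[4-methoxy-5-(3-methylbut-2-en-1-yl)-2-(TIPS-oxy)phenyl]-2,3-dihydro-4H-chromen-4-one, via ortho-hydroxyaryl vinyl ketone 8 (not isolated)
Conditions: hν (254 nm, quartz), degassed MeCN (0.005 M), 20 °C; then lamp off, Et3N (0.2 equiv), 20 °C
Reagents that add atoms: none
Why: Excitation of the aryl ester chromophore of 7 cleaves the ArO–C(=O) bond to a caged 3-hydroxyphenoxyl/2-arylacryloyl radical pair, which recombines at a ring carbon and tautomerizes to the hydroxyaryl ketone (photo-Fries rearrangement), forming the C4–C4a bond. The selectivity needed is the site of acyl return, and ring A secures it: because the second ring oxygen is a free OH meta to the ester oxygen, return to the carbon ortho and to the carbon para to the ester oxygen gives one and the same 2,4-dihydroxyphenyl ketone 8, and only return to the hindered carbon between the two oxygens leads elsewhere. The acyl radical is vinylic and so should not lose CO, and 8 is shielded from further photochemistry by excited-state proton transfer in its ortho-hydroxy ketone unit. With the lamp off, Et3N makes the ortho phenol of 8 the nucleophile for a 6-endo-trig oxa-Michael closure of ring C onto the unsubstituted C2 methylene (O1–C2 bond), the para OH being unable to reach. C3 arises by unselective protonation of the resulting enol, so 9 is racemic by design and the configuration is fixed in step 7; the base is added only after irradiation so that the α-aryl ketone 9, which could undergo photochemical α-cleavage, is never irradiated. The closest known reaction type is the photo-Fries rearrangement of aryl esters of α,β-unsaturated acids followed by base-induced oxa-Michael closure to chroman-4-ones, together with the rearrangement of resorcinol monobenzoate to 2,4-dihydroxybenzophenone.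

Step 6
Reactants: 9 racemic 7-hydroxy-3-[4-methoxy-5-(3-methylbut-2-en-1-yl)-2-(TIPS-oxy)phenyl]-2,3-dihydro-4H-chromen-4-one
Product: 10 racemic 3-[4-methoxy-5-(3-methylbut-2-en-1-yl)-2-(TIPS-oxy)phenyl]-7-(TIPS-oxy)-2,3-dihydro-4H-chromen-4-one
Conditions: TIPSCl, imidazole, DMF, 20 °C
Reagents that add atoms: chlorotri(propan-2-yl)silane, CC(C)[Si](Cl)(C(C)C)C(C)C
Why: The acidic C7 phenol, para to the ketone, is silylated under standard imidazole conditions (silyl ether formation) so that the later hypervalent iodine oxidation meets no free phenol, and since C3 is still racemic the mild base does no harm.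

Step 7
Reactants: 10 racemic 3-[4-methoxy-5-(3-methylbut-2-en-1-yl)-2-(TIPS-oxy)phenyl]-7-(TIPS-oxy)-2,3-dihydro-4H-chromen-4-one
Product: 11 (3S,4S)-3-[4-methoxy-5-(3-methylbut-2-en-1-yl)-2-(TIPS-oxy)phenyl]-7-(TIPS-oxy)-3,4-dihydro-2H-chromen-4-ol (3,4-cis)
Conditions: RuCl[(S,S)-TsDPEN](p-cymene) (2 mol %), HCO2H/Et3N (1:1), EtOAc, 40 °C
Reagents that add atoms: none
Why: In this Noyori–Ikariya asymmetric transfer hydrogenation with dynamic kinetic resolution, Et3N keeps the two C3 epimers of 10 in fast exchange through the enol while the (S,S) catalyst reduces the (3S) ketone faster and delivers hydride to the carbonyl face anti to the C3 aryl group, so that C4 should become S and C3 should be fixed as S in the cis alcohol, the isolated prenyl alkene being untouched.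

Step 8
Reactants: 11 (3S,4S)-3-[4-methoxy-5-(3-methylbut-2-en-1-yl)-2-(TIPS-oxy)phenyl]-7-(TIPS-oxy)-3,4-dihydro-2H-chromen-4-ol
Product: 12 (3S)-3-[4-methoxy-5-(3-methylbut-2-en-1-yl)-2-(TIPS-oxy)phenyl]-7-(TIPS-oxy)-2,3-dihydro-4H-chromen-4-one
Conditions: Dess–Martin periodinane, CH2Cl2, 0 °C; cold, brief work-up
Reagents that add atoms: none
Why: Dess–Martin oxidation passes through an alkoxyperiodinane under near-neutral, non-enolizing conditions at 0 °C, so the C4 carbinol should return to the ketone with the (3S) centre of step 7 kept, the prenyl alkene and the silyl ethers being inert.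

Step 9
Reactants: 12 (3S)-3-[4-methoxy-5-(3-methylbut-2-en-1-yl)-2-(TIPS-oxy)phenyl]-7-(TIPS-oxy)-2,3-dihydro-4H-chromen-4-one
Product: 13 (3S)-7-hydroxy-3-[2-hydroxy-4-methoxy-5-(3-methylbut-2-en-1-yl)phenyl]-2,3-dihydro-4H-chromen-4-one
Conditions: Bu4NF, AcOH (1:1.5), THF, 0 °C
Reagents that add atoms: none
Why: Fluoride cleaves both aryl silyl ethers at 0 °C (desilylation) and the acetic acid buffer protonates the phenoxides as they form, so that no base able to enolize C3 builds up and the (3S) configuration and the prenyl alkene should remain intact.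

**Compound list**

1 | 1-(5-bromo-2-hydroxy-4-methoxyphenyl)ethanone | CC(=O)c1cc(Br)c(OC)cc1O | starting material
2 | 1-[5-bromo-4-methoxy-2-(TIPS-oxy)phenyl]ethanone | CC(=O)c1cc(Br)c(OC)cc1O[Si](C(C)C)(C(C)C)C(C)C | intermediate
3 | tributyl(3-methylbut-2-en-1-yl)stannane | CCCC[Sn](CCCC)(CCCC)CC=C(C)C | starting material
4 | 1-[4-methoxy-5-(3-methylbut-2-en-1-yl)-2-(TIPS-oxy)phenyl]ethanone | CC(=O)c1cc(CC=C(C)C)c(OC)cc1O[Si](C(C)C)(C(C)C)C(C)C | intermediate
5 | 1-[4-methoxy-5-(3-methylbut-2-en-1-yl)-2-(TIPS-oxy)phenyl]ethenyl trifluoromethanesulfonate | C=C(OS(=O)(=O)C(F)(F)F)c1cc(CC=C(C)C)c(OC)cc1O[Si](C(C)C)(C(C)C)C(C)C | intermediate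
6 | resorcinol (benzene-1,3-diol) | Oc1cccc(O)c1 | starting material
7 | 3-hydroxyphenyl 2-[4-methoxy-5-(3-methylbut-2-en-1-yl)-2-(TIPS-oxy)phenyl]prop-2-enoate | C=C(C(=O)Oc1cccc(O)c1)c1cc(CC=C(C)C)c(OC)cc1O[Si](C(C)C)(C(C)C)C(C)C | intermediate
8 | 1-(2,4-dihydroxyphenyl)-2-[4-methoxy-5-(3-methylbut-2-en-1-yl)-2-(TIPS-oxy)phenyl]prop-2-en-1-one (formed in the flask in step 5) | C=C(C(=O)c1ccc(O)cc1O)c1cc(CC=C(C)C)c(OC)cc1O[Si](C(C)C)(C(C)C)C(C)C | intermediate
9 | racemic 7-hydroxy-3-[4-methoxy-5-(3-methylbut-2-en-1-yl)-2-(TIPS-oxy)phenyl]-2,3-dihydro-4H-chromen-4-one | COc1cc(O[Si](C(C)C)(C(C)C)C(C)C)c(C2COc3cc(O)ccc3C2=O)cc1CC=C(C)C | intermediate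
10 | racemic 3-[4-methoxy-5-(3-methylbut-2-en-1-yl)-2-(TIPS-oxy)phenyl]-7-(TIPS-oxy)-2,3-dihydro-4H-chromen-4-one | COc1cc(O[Si](C(C)C)(C(C)C)C(C)C)c(C2COc3cc(O[Si](C(C)C)(C(C)C)C(C)C)ccc3C2=O)cc1CC=C(C)C | intermediate
11 | (3S,4S)-3-[4-methoxy-5-(3-methylbut-2-en-1-yl)-2-(TIPS-oxy)phenyl]-7-(TIPS-oxy)-3,4-dihydro-2H-chromen-4-ol (3,4-cis) | COc1cc(O[Si](C(C)C)(C(C)C)C(C)C)c([C@H]2COc3cc(O[Si](C(C)C)(C(C)C)C(C)C)ccc3[C@H]2O)cc1CC=C(C)C | intermediate
12 | (3S)-3-[4-methoxy-5-(3-methylbut-2-en-1-yl)-2-(TIPS-oxy)phenyl]-7-(TIPS-oxy)-2,3-dihydro-4H-chromen-4-one | COc1cc(O[Si](C(C)C)(C(C)C)C(C)C)c([C@H]2COc3cc(O[Si](C(C)C)(C(C)C)C(C)C)ccc3C2=O)cc1CC=C(C)C | intermediate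
13 | (3S)-7-hydroxy-3-[2-hydroxy-4-methoxy-5-(3-methylbut-2-en-1-yl)phenyl]-2,3-dihydro-4H-chromen-4-one | COc1cc(O)c([C@H]2COc3cc(O)ccc3C2=O)cc1CC=C(C)C | target

**Count**

Total step count: 9. Longest linear sequence: 9 steps (1 to 13).

**Steps most likely to fail**

Step 5. The light may be taken up mainly by the styrene-type chromophore of ring B and lost without cleavage of the ester bond, the radical pair may leave the solvent cage and return resorcinol, or the acrylate may oligomerize. The fallback sets out from 5 and comes back at 10, and makes the C4–C4a bond by organolithium acylation instead of acyl migration.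
- Aminocarbonylation of 5 (Pd(OAc)2, Xantphos, CO, MeNH(OMe)·HCl, Et3N, MeCN) would give the Weinreb amide N-methoxy-N-methyl-2-[4-methoxy-5-(3-methylbut-2-en-1-yl)-2-(TIPS-oxy)phenyl]prop-2-enamide F1.
- Commercial 4-bromobenzene-1,3-diol (Oc1ccc(Br)c(O)c1) would be silylated (TIPSCl, imidazole, DMF) to 1-bromo-2,4-bis(TIPS-oxy)benzene F2.
- Bromine–lithium exchange on F2 (n-BuLi, THF, −78 °C) and addition to F1 would give the aryl vinyl ketone 1-[2,4-bis(TIPS-oxy)phenyl]-2-[4-methoxy-5-(3-methylbut-2-en-1-yl)-2-(TIPS-oxy)phenyl]prop-2-en-1-one F3.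
- Bu4NF/AcOH in THF would remove all three silyl groups, and the freed ortho phenol of ring A would close ring C by the same 6-endo oxa-Michael addition to give racemic 7-hydroxy-3-[2-hydroxy-4-methoxy-5-(3-methylbut-2-en-1-yl)phenyl]-2,3-dihydro-4H-chromen-4-one F4.
- Silylation of both phenols of F4 (TIPSCl, imidazole, DMF, 40 °C) would return 10.

Step 4. Both hydroxyl groups of resorcinol may be acylated, phenolysis of the acylpalladium may be slow, or the phenol may add in conjugate fashion to the acrylate under the amine base. The fallback sets out from 5 and comes back at 7, and forms the ester bond by carbodiimide coupling instead of at the metal.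
- Hydroxycarbonylation of 5 (Pd(OAc)2, dppf, CO, KOAc, DMF, then water) would give 2-[4-methoxy-5-(3-methylbut-2-en-1-yl)-2-(TIPS-oxy)phenyl]prop-2-enoic acid F5.
- Steglich esterification of F5 with an excess of 6 (DCC, catalytic DMAP, CH2Cl2, 0 °C) would give 7.

Step 8. Enolization at C3 during oxidation, work-up or chromatography may erode the enantiomeric purity. The fallback sets out from 10 and comes back at 12, and sets C3 by enantioselective protonation without passing through the alcohol.
- O-Acylation of the potassium enolate of 10 (KN(SiMe3)2, allyl chloroformate, THF, −78 °C) would give the enol carbonate 3-[4-methoxy-5-(3-methylbut-2-en-1-yl)-2-(TIPS-oxy)phenyl]-7-(TIPS-oxy)-2H-chromen-4-yl prop-2-en-1-yl carbonate F6.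
- Palladium-catalysed decarboxylative protonation of F6 (Pd2(dba)3, the t-BuPHOX antipode that furnishes the (3S) ketone, Meldrum's acid, 1,4-dioxane, 40 °C) would protonate the chiral palladium enolate at C3 under neutral conditions and give 12. The sense of induction would be established on a model substrate.

Further compounds
F1 | step 5 | N-methoxy-N-methyl-2-[4-methoxy-5-(3-methylbut-2-en-1-yl)-2-(TIPS-oxy)phenyl]prop-2-enamide | C=C(C(=O)N(C)OC)c1cc(CC=C(C)C)c(OC)cc1O[Si](C(C)C)(C(C)C)C(C)C
F2 | step 5 | 1-bromo-2,4-bis(TIPS-oxy)benzene | Brc1ccc(O[Si](C(C)C)(C(C)C)C(C)C)cc1O[Si](C(C)C)(C(C)C)C(C)C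
F3 | step 5 | 1-[2,4-bis(TIPS-oxy)phenyl]-2-[4-methoxy-5-(3-methylbut-2-en-1-yl)-2-(TIPS-oxy)phenyl]prop-2-en-1-one | C=C(C(=O)c1ccc(O[Si](C(C)C)(C(C)C)C(C)C)cc1O[Si](C(C)C)(C(C)C)C(C)C)c1cc(CC=C(C)C)c(OC)cc1O[Si](C(C)C)(C(C)C)C(C)C
F4 | step 5 | racemic 7-hydroxy-3-[2-hydroxy-4-methoxy-5-(3-methylbut-2-en-1-yl)phenyl]-2,3-dihydro-4H-chromen-4-one | COc1cc(O)c(C2COc3cc(O)ccc3C2=O)cc1CC=C(C)C
F5 | step 4 | 2-[4-methoxy-5-(3-methylbut-2-en-1-yl)-2-(TIPS-oxy)phenyl]prop-2-enoic acid | C=C(C(=O)O)c1cc(CC=C(C)C)c(OC)cc1O[Si](C(C)C)(C(C)C)C(C)C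
F6 | step 8 | 3-[4-methoxy-5-(3-methylbut-2-en-1-yl)-2-(TIPS-oxy)phenyl]-7-(TIPS-oxy)-2H-chromen-4-yl prop-2-en-1-yl carbonate | C=CCOC(=O)OC1=C(c2cc(CC=C(C)C)c(OC)cc2O[Si](C(C)C)(C(C)C)C(C)C)COc2cc(O[Si](C(C)C)(C(C)C)C(C)C)ccc12
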